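The route rests on cutting the bond between C2 of the benzofuran (rings A and B) and C4′ of the dihydrobenzofuran (benzene ring C, dihydrofuran ring D). In ring C the carbons C4′ (biaryl), C3a′ (benzylic) and C7a′ (oxygen-bearing) are contiguous, so C4′ and C3a′ become the two ends of a 3-alkoxyaryne. In one operation the C2-lithiated 7-geranylbenzofuran adds to the aryne carbon remote from oxygen. The ortho-alkoxy aryllithium thus formed opens an enantiopure epoxide, which brings in C3′, the C2′ stereocentre and the CMe2O unit. The precursors are a C2–H benzofuran, a bromofluororesorcinol bis-acetal and a glycidate-derived epoxide. Ring D closes afterwards by double inversion.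

Key step: step 7

Remark on the chemistry: the stereocentre C2′ of the target is read as (S). SEM = 2-(trimethylsilyl)ethoxymethyl, TES = triethylsilyl, geranyl = (2E)-3,7-dimethylocta-2,6-dien-1-yl. Primed locants belong to the dihydrobenzofuran unit.

Step 1
Reactants: 1 benzofuran-6-ol
Product: 2 6-(SEM-oxy)benzofuran
Conditions: SEMCl, i-Pr2NEt, CH2Cl2, 0 °C to rt
Reagents that add atoms: SEMCl C[Si](C)(C)CCOCCl
Why: O-Alkylation of the phenol with the highly reactive chloromethyl ether (Williamson-type acetal formation) should be clean and installs a group that directs ortho-metalation, withstands organolithiums and is later removed by fluoride.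

Step 2
Reactants: 2 6-(SEM-oxy)benzofuran; 3 geranyl bromide
Product: 7 2-(trimethylsilyl)-7-geranyl-6-(SEM-oxy)benzofuran, via 2-lithiobenzofuran 4 (not isolated), via 2-silylbenzofuran 5 (not isolated), via 7-lithio-2-silylbenzofuran 6 (not isolated)
Conditions: n-BuLi, THF, −78 °C; TMSCl, −78 to 0 °C; s-BuLi, TMEDA, −78 to −40 °C; 3, −78 °C to rt
Reagents that add atoms: chlorotrimethylsilane C[Si](C)(C)Cl
Why: The first lithiation takes the most acidic proton (C2–H next to the furan oxygen) and silylation blocks that site, so the second base effects a directed ortho-metalation at C7 between O1 and the SEM acetal, and the aryllithium displaces the primary allylic bromide by SN2 alkylation without touching the E double bond.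

Step 3
Reactants: 7 2-(trimethylsilyl)-7-geranyl-6-(SEM-oxy)benzofuran
Product: 8 7-geranyl-6-(SEM-oxy)benzofuran
Conditions: TBAF (1.1 equiv), wet THF, 0 °C
Reagents that add atoms: none
Why: Fluoride-induced protodesilylation should cleave the C2–Si bond, whose departing carbanion is stabilised by the adjacent ring oxygen, at a temperature at which aryl SEM acetals are inert.

Step 4
Reactants: 9 5-fluororesorcinol
Product: 10 1-fluoro-3,5-bis(SEM-oxy)benzene
Conditions: SEMCl (2.4 equiv), i-Pr2NEt, CH2Cl2, 0 °C to rt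
Reagents that add atoms: SEMCl C[Si](C)(C)CCOCCl
Why: Twofold O-alkylation of the resorcinol (Williamson-type acetal formation) gives the symmetrical bis-acetal whose oxygen atoms later polarise the aryne.

Step 5
Reactants: 10 1-fluoro-3,5-bis(SEM-oxy)benzene
Product: 11 2-bromo-1-fluoro-3,5-bis(SEM-oxy)benzene
Conditions: NBS (1.0 equiv), MeCN, 0 °C
Reagents that add atoms: N-bromosuccinimide O=C1CCC(=O)N1Br
Why: Electrophilic aromatic bromination should go to C2, which is para to one acetal oxygen, ortho to the other and flanked only by small fluorine, rather than to C4, which is crowded between two SEM-oxy groups.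

Step 6
Reactants: 12 methyl (2S)-oxirane-2-carboxylate (methyl (S)-glycidate)
Product: 14 triethyl({2-[(2S)-oxiran-2-yl]propan-2-yl}oxy)silane, via lithium alkoxide 13 (not isolated)
Conditions: MeLi (2.0 equiv), Et2O, −78 °C; TESCl (2.2 equiv), −78 °C to rt
Reagents that add atoms: methyllithium [Li]C; chlorotriethylsilane CC[Si](Cl)(CC)CC
Why: Twofold 1,2-addition of methyllithium to the ester is much faster at −78 °C than epoxide opening, the stereocentre comes unchanged from the chiral pool because none of its bonds is broken, and the tertiary lithium alkoxide is silylated in the same flask (the excess TESCl also takes up the methoxide).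

Step 7
Reactants: 8 7-geranyl-6-(SEM-oxy)benzofuran; 11 2-bromo-1-fluoro-3,5-bis(SEM-oxy)benzene; 14 (S)-TES epoxide
Product: 19 (2S)-1-{2-[7-geranyl-6-(SEM-oxy)benzofuran-2-yl]-4,6-bis(SEM-oxy)phenyl}-3-methyl-3-(triethylsilyloxy)butan-2-ol, via 2-lithiobenzofuran 15 (not isolated), via fluoroaryllithium 16 (not isolated), via aryne 17 (not isolated), via biaryllithium 18 (not isolated)
Conditions: 8 (1.2 equiv), n-BuLi, THF, −78 °C (flask A); 11, t-BuLi (2.0 equiv), THF, −78 °C (flask B); A into B by cannula, −78 to −30 °C; then 14 (2 equiv), BF3·OEt2, −78 °C; H2O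
Reagents that add atoms: none
Why: Bromine–lithium exchange converts 11 into 16, which loses LiF on warming to give aryne 17; 15, made by deprotonation of C2–H (the most acidic C–H of 8), adds to 17, and the resulting aryllithium 18 opens the BF3-activated epoxide 14 by SN2 attack at its CH2 terminus. The closest known reaction type is the addition of aryllithium or arylmagnesium reagents to 3-alkoxyarynes followed by an electrophilic quench of the 2-metalated biaryl, here combined with the BF3-promoted opening of epoxides by aryllithiums. No ring is closed in this step. No stereocentre is created: the carbinol carbon comes from 14 with all four of its bonds intact, so it stays (S). The regioselectivity needed is attack of 15 at the aryne carbon remote from the flanking SEM-oxy group (future C4′), which is secured because that inductively withdrawing oxygen (future O1′ on C7a′) distorts the triple bond and stabilises, with chelation by the acetal, the carbanion that develops beside it at future C3a′, while the second SEM-oxy group lies too far away to compete. The chemoselectivity needed is capture of 17 by 15 rather than by 16 or 18 and survival of 18 until 14 is added, which is helped by the slow release of 17 into an excess of unhindered 15, by the two ortho substituents that shield 16 and 18, and by the absence of amines or other proton sources.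

Step 8
Reactants: 19 (S)-alcohol
Product: 20 (2S)-1-{2-[7-geranyl-6-(SEM-oxy)benzofuran-2-yl]-4,6-bis(SEM-oxy)phenyl}-3-methyl-3-(triethylsilyloxy)butan-2-yl methanesulfonate
Conditions: MsCl, Et3N, CH2Cl2, 0 °C
Reagents that add atoms: methanesulfonyl chloride CS(=O)(=O)Cl
Why: Mesylation via sulfene is little affected by the hindrance around the secondary alcohol and breaks only the O–H bond, so the (S) configuration is kept.

Step 9
Reactants: 20 (S)-mesylate
Product: 22 2-[(2S)-6-hydroxy-2-(2-hydroxypropan-2-yl)-2,3-dihydrobenzofuran-4-yl]-7-geranylbenzofuran-6-ol (target), via tris-SEM epoxide 21 (not isolated)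
Conditions: TBAF (10 equiv), THF, 0 °C, 1 h; then DMPU, 70 °C; H2O
Reagents that add atoms: none
Why: At 0 °C fluoride removes only the TES group and the tertiary alkoxide displaces the neighbouring mesylate (3-exo-tet SN2, first inversion) to give (R)-epoxide 21, and on heating the fluoride-induced fragmentation of the three SEM acetals frees the phenoxides, of which the one on C7a′ opens the epoxide at its less substituted carbon (5-exo-tet SN2, second inversion), so that C2′ ends up (S) by net retention.

Compound list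
1 | benzofuran-6-ol | Oc1ccc2ccoc2c1 | starting material
2 | 6-(SEM-oxy)benzofuran | C[Si](C)(C)CCOCOc1ccc2ccoc2c1 | intermediate
3 | geranyl bromide, (2E)-1-bromo-3,7-dimethylocta-2,6-diene | CC(C)=CCC/C(C)=C/CBr | starting material
4 | 2-lithio-6-(SEM-oxy)benzofuran | [Li]c1cc2ccc(OCOCC[Si](C)(C)C)cc2o1 | intermediate
5 | 2-(trimethylsilyl)-6-(SEM-oxy)benzofuran | C[Si](C)(C)c1cc2ccc(OCOCC[Si](C)(C)C)cc2o1 | intermediate
6 | 7-lithio-2-(trimethylsilyl)-6-(SEM-oxy)benzofuran | C[Si](C)(C)c1cc2ccc(OCOCC[Si](C)(C)C)c([Li])c2o1 | intermediate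
7 | 2-(trimethylsilyl)-7-geranyl-6-(SEM-oxy)benzofuran | CC(C)=CCC/C(C)=C/Cc1c(OCOCC[Si](C)(C)C)ccc2cc([Si](C)(C)C)oc12 | intermediate
8 | 7-geranyl-6-(SEM-oxy)benzofuran | CC(C)=CCC/C(C)=C/Cc1c(OCOCC[Si](C)(C)C)ccc2ccoc12 | intermediate
9 | 5-fluororesorcinol (5-fluorobenzene-1,3-diol) | Oc1cc(O)cc(F)c1 | starting material
10 | 1-fluoro-3,5-bis(SEM-oxy)benzene | Fc1cc(OCOCC[Si](C)(C)C)cc(OCOCC[Si](C)(C)C)c1 | intermediate
11 | 2-bromo-1-fluoro-3,5-bis(SEM-oxy)benzene | Fc1cc(OCOCC[Si](C)(C)C)cc(OCOCC[Si](C)(C)C)c1Br | intermediate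
12 | methyl (2S)-oxirane-2-carboxylate | COC(=O)[C@@H]1CO1 | starting material
13 | lithium 2-[(2S)-oxiran-2-yl]propan-2-olate | [Li+].[O-]C(C)(C)[C@@H]1CO1 | intermediate
14 | triethyl({2-[(2S)-oxiran-2-yl]propan-2-yl}oxy)silane | CC[Si](CC)(CC)OC(C)(C)[C@@H]1CO1 | intermediate
15 | 2-lithio-7-geranyl-6-(SEM-oxy)benzofuran | CC(C)=CCC/C(C)=C/Cc1c(OCOCC[Si](C)(C)C)ccc2cc([Li])oc12 | intermediate
16 | 2-fluoro-4,6-bis(SEM-oxy)phenyllithium | [Li]c1c(F)cc(OCOCC[Si](C)(C)C)cc1OCOCC[Si](C)(C)C | intermediate
17 | 3,5-bis(SEM-oxy)benzyne | C1#CC(OCOCC[Si](C)(C)C)=CC(OCOCC[Si](C)(C)C)=C1 | intermediate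
18 | 2-[7-geranyl-6-(SEM-oxy)benzofuran-2-yl]-4,6-bis(SEM-oxy)phenyllithium | CC(C)=CCC/C(C)=C/Cc1c(OCOCC[Si](C)(C)C)ccc2cc(-c3cc(OCOCC[Si](C)(C)C)cc(OCOCC[Si](C)(C)C)c3[Li])oc12 | intermediate
19 | (2S)-1-{2-[7-geranyl-6-(SEM-oxy)benzofuran-2-yl]-4,6-bis(SEM-oxy)phenyl}-3-methyl-3-(triethylsilyloxy)butan-2-ol | CC(C)=CCC/C(C)=C/Cc1c(OCOCC[Si](C)(C)C)ccc2cc(-c3cc(OCOCC[Si](C)(C)C)cc(OCOCC[Si](C)(C)C)c3C[C@H](O)C(C)(C)O[Si](CC)(CC)CC)oc12 | intermediate
20 | methanesulfonate of 19, (2S) | CC(C)=CCC/C(C)=C/Cc1c(OCOCC[Si](C)(C)C)ccc2cc(-c3cc(OCOCC[Si](C)(C)C)cc(OCOCC[Si](C)(C)C)c3C[C@H](OS(C)(=O)=O)C(C)(C)O[Si](CC)(CC)CC)oc12 | intermediate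
21 | 2-(2-{[(2R)-3,3-dimethyloxiran-2-yl]methyl}-3,5-bis(SEM-oxy)phenyl)-7-geranyl-6-(SEM-oxy)benzofuran | CC(C)=CCC/C(C)=C/Cc1c(OCOCC[Si](C)(C)C)ccc2cc(-c3cc(OCOCC[Si](C)(C)C)cc(OCOCC[Si](C)(C)C)c3C[C@H]4OC4(C)C)oc12 | intermediate
22 | 2-[(2S)-6-hydroxy-2-(2-hydroxypropan-2-yl)-2,3-dihydrobenzofuran-4-yl]-7-geranylbenzofuran-6-ol | CC(C)=CCC/C(C)=C/Cc1c(O)ccc2cc(-c3cc(O)cc4c3C[C@@H](C(C)(C)O)O4)oc12 | target

Total step count: 9.
Longest linear sequence: 6 steps (1, 2, 3, 7, 8, 9).

Steps most likely to fail

Step 7.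
- **What may go wrong:** The aryne may be consumed by 16 or 18 instead of 15 (oligomerisation). Alternatively, 18 may be protonated before the epoxide is opened, for instance by the benzylic–allylic CH2 of the geranyl chain.
- **Fallback:** It makes the same C2–C4′ bond by cross-coupling. It sets out from 8 and 14 and comes back at 19.
- **Arene partner:** 5-Bromoresorcinol F1 is converted with SEMCl/i-Pr2NEt into 1-bromo-3,5-bis(SEM-oxy)benzene F2. NIS in MeCN iodinates F2 para to one acetal oxygen and next to bromine to give 1-bromo-2-iodo-3,5-bis(SEM-oxy)benzene F3. i-PrMgCl·LiCl at −40 °C exchanges only the iodine, and the resulting 2-bromo-4,6-bis(SEM-oxy)phenylmagnesium chloride F4 opens 14 under CuI catalysis to the (S)-bromo alcohol F5.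
- **Coupling:** Compound 8 is lithiated to 15 and transmetalated with ZnCl2 to the benzofuran-2-ylzinc chloride F6. A Negishi coupling of F6 with F5 (Pd(OAc)2, SPhos, THF) tolerates the free hydroxyl group and gives 19.

Step 9.
- **What may go wrong:** Early loss of the SEM group on the C7a′ oxygen could let the phenoxide displace the mesylate directly, which erodes the configuration. Hot basic fluoride could also eliminate the mesylate, and the freed phenoxides could capture the released formaldehyde.
- **Fallback:** It separates deprotection from C–O bond formation. It sets out from 8 and 11 and comes back at 22.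
- **Enantiomeric series:** Methyl (R)-glycidate F7 is taken through the operations of step 6, by way of lithium (R)-alkoxide F8, to the (R)-TES epoxide F9. In the operation of step 7, F9 gives the (R)-alcohol F10.
- **Closure:** With no leaving group in the molecule, TBAF in THF/DMPU strips the TES and the three SEM groups to the (R)-pentaol F11. A Mitsunobu cyclodehydration (PPh3, DIAD, THF, 0 °C) then activates only the secondary alcohol. The neighbouring phenol displaces it in a 5-exo-tet SN2 closure with a single inversion to give (S)-22.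

Step 2.
- **What may go wrong:** Incomplete blocking of C2, competing metalation at C5, or allylic transposition and homocoupling of the bromide could spoil the one-pot sequence.
- **Fallback:** It avoids organolithium chemistry. It sets out from 1 and 3 and comes back at 8.
- **C-alkylation:** The sodium phenoxide of 1 (NaH, toluene) is alkylated with 3 under heterogeneous non-polar conditions that favour ortho-C- over O-alkylation. Attack through C7 keeps the furan sextet intact in the cyclohexadienone intermediate, whereas attack through C5 would destroy it. 7-Geranylbenzofuran-6-ol F12 should therefore be the main C-alkylation product, and SEMCl/i-Pr2NEt then gives 8.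

Further compounds
F1 | step 7 | 5-bromoresorcinol | Oc1cc(O)cc(Br)c1
F2 | step 7 | 1-bromo-3,5-bis(SEM-oxy)benzene | C[Si](C)(C)CCOCOc1cc(Br)cc(OCOCC[Si](C)(C)C)c1
F3 | step 7 | 1-bromo-2-iodo-3,5-bis(SEM-oxy)benzene | C[Si](C)(C)CCOCOc1cc(OCOCC[Si](C)(C)C)c(I)c(Br)c1
F4 | step 7 | 2-bromo-4,6-bis(SEM-oxy)phenylmagnesium chloride | C[Si](C)(C)CCOCOc1cc(OCOCC[Si](C)(C)C)c([Mg]Cl)c(Br)c1
F5 | step 7 | (2S)-1-[2-bromo-4,6-bis(SEM-oxy)phenyl]-3-methyl-3-(triethylsilyloxy)butan-2-ol | C[Si](C)(C)CCOCOc1cc(Br)c(C[C@H](O)C(C)(C)O[Si](CC)(CC)CC)c(OCOCC[Si](C)(C)C)c1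
F6 | step 7 | [7-geranyl-6-(SEM-oxy)benzofuran-2-yl]zinc chloride | CC(C)=CCC/C(C)=C/Cc1c(OCOCC[Si](C)(C)C)ccc2cc([Zn]Cl)oc12
F7 | step 9 | methyl (2R)-oxirane-2-carboxylate | COC(=O)[C@H]1CO1
F8 | step 9 | lithium 2-[(2R)-oxiran-2-yl]propan-2-olate | [Li+].[O-]C(C)(C)[C@H]1CO1
F9 | step 9 | triethyl({2-[(2R)-oxiran-2-yl]propan-2-yl}oxy)silane | CC[Si](CC)(CC)OC(C)(C)[C@H]1CO1
F10 | step 9 | (2R)-1-{2-[7-geranyl-6-(SEM-oxy)benzofuran-2-yl]-4,6-bis(SEM-oxy)phenyl}-3-methyl-3-(triethylsilyloxy)butan-2-ol | CC(C)=CCC/C(C)=C/Cc1c(OCOCC[Si](C)(C)C)ccc2cc(-c3cc(OCOCC[Si](C)(C)C)cc(OCOCC[Si](C)(C)C)c3C[C@@H](O)C(C)(C)O[Si](CC)(CC)CC)oc12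
F11 | step 9 | (2R)-1-[2-(7-geranyl-6-hydroxybenzofuran-2-yl)-4,6-dihydroxyphenyl]-3-methylbutane-2,3-diol | CC(C)=CCC/C(C)=C/Cc1c(O)ccc2cc(-c3cc(O)cc(O)c3C[C@@H](O)C(C)(C)O)oc12
F12 | step 2 | 7-geranylbenzofuran-6-ol | CC(C)=CCC/C(C)=C/Cc1c(O)ccc2ccoc12
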